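**Strategy.** Everything rests on building ring A instead of buying it. In ring A (C4a to C8a) the ring oxygen sits on C8a, one methoxy group on the para carbon C6 and a second next door on C7. That is a 4-alkoxyphenol, the product type of a chromium carbene benzannulation. One operation joins a 1-methoxyvinyl(methoxy)carbene complex (C6, C7, C8), one of its CO ligands (C8a with the future O1) and a terminal alkyne (C5, C4a) through the bonds C5–C6, C4a–C8a and C8–C8a. The alkyne, made from zingerone, already holds C4 as a silyl ether, C3, the C2 ketone and the protected guaiacol arm.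

Key step: step 6

Remark: atom labels (O1, C2 to C8a) follow chromone numbering of the target; the target is achiral, and the silyloxy carbinol centre made in step 3 is carried as a racemate until step 9 turns it into the C4 carbonyl.

Remark: the guaiacol oxygen is carried as a methoxymethyl (MOM) ether and the new ring A phenol as an acetate, so that one acid treatment at the end removes both and closes the pyranone ring.

**Step 1**
Reactants: 1 methyl vinyl ether; 2 chromium hexacarbonyl Cr(CO)6
Product: 5 pentacarbonyl[methoxy(1-methoxyethenyl)carbene]chromium, via 1-methoxyvinyllithium 3 (not isolated), via lithium acylchromate 4 (not isolated)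
Conditions: tert-butyllithium (tBuLi), THF, −78 to 0 °C; Cr(CO)6, Et2O/THF, −78 °C to rt; concentrate; Me3OBF4, CH2Cl2, 0 °C; fast filtration through silica under argon
Reagents that add atoms: trimethyloxonium tetrafluoroborate, C[O+](C)C.F[B-](F)(F)F
Why: Fischer carbene synthesis, in which the enol ether is lithiated at its α-carbon, the vinyllithium adds to a CO ligand of Cr(CO)6 to give the acylchromate, and the hard oxonium salt alkylates the acylate oxygen to give the methoxycarbene.

**Step 2**
Reactants: 6 4-(4-hydroxy-3-methoxyphenyl)butan-2-one (zingerone)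
Product: 7 4-[3-methoxy-4-(methoxymethoxy)phenyl]butan-2-one
Conditions: MOMCl, iPr2NEt, CH2Cl2, 0 °C to rt
Reagents that add atoms: chloromethyl methyl ether, COCCl
Why: Williamson-type O-alkylation of the phenol by the α-chloro ether installs an acetal that survives amide base, fluoride, the carbene complex and the oxidant, and falls in the final acid step.

**Step 3**
Reactants: 7 4-[3-methoxy-4-(methoxymethoxy)phenyl]butan-2-one; 8 3-(trimethylsilyl)prop-2-ynal
Product: 10 racemic 5-hydroxy-1-[3-methoxy-4-(methoxymethoxy)phenyl]-7-(trimethylsilyl)hept-6-yn-3-one, via lithium enolate 9 (not isolated)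
Conditions: lithium diisopropylamide LiN(iPr)2, THF, −78 °C; then 8, −78 °C; aqueous NH4Cl at −78 °C
Reagents that add atoms: none
Why: Kinetic deprotonation by the hindered amide takes the methyl group and the lithium enolate adds 1,2 to the non-enolisable ynal (directed aldol addition); the carbinol stereocentre forms without control and is carried as a racemate because step 9 erases it.

**Step 4**
Reactants: 10 racemic 5-hydroxy-1-[3-methoxy-4-(methoxymethoxy)phenyl]-7-(trimethylsilyl)hept-6-yn-3-one
Product: 11 racemic 5-[(tert-butyldimethylsilyl)oxy]-1-[3-methoxy-4-(methoxymethoxy)phenyl]-7-(trimethylsilyl)hept-6-yn-3-one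
Conditions: TBSCl, imidazole, DMF, rt
Reagents that add atoms: tert-butyldimethylsilyl chloride, CC(C)(C)[Si](C)(C)Cl
Why: Imidazole-promoted O-silylation of the secondary propargylic alcohol blocks retro-aldol cleavage and supplies the bulky, non-nucleophilic oxygen substituent that the benzannulation needs, while silyl triflates are avoided because they can cleave aryl MOM ethers.

**Step 5**
Reactants: 11 racemic 5-[(tert-butyldimethylsilyl)oxy]-1-[3-methoxy-4-(methoxymethoxy)phenyl]-7-(trimethylsilyl)hept-6-yn-3-one
Product: 12 racemic 5-[(tert-butyldimethylsilyl)oxy]-1-[3-methoxy-4-(methoxymethoxy)phenyl]hept-6-yn-3-one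
Conditions: AgNO3 (0.1 equiv), acetone/H2O, rt, dark
Reagents that add atoms: none
Why: Silver-catalysed protodesilylation of the alkynylsilane runs through a silver acetylide under neutral conditions, so the alkyl silyl ether stays and the base that would eliminate the β-silyloxy group of the ketone is avoided.

**Step 6**
Reactants: 12 racemic 5-[(tert-butyldimethylsilyl)oxy]-1-[3-methoxy-4-(methoxymethoxy)phenyl]hept-6-yn-3-one; 5 pentacarbonyl[methoxy(1-methoxyethenyl)carbene]chromium
Product: 14 racemic 5-[(tert-butyldimethylsilyl)oxy]-5-(2-hydroxy-4,5-dimethoxyphenyl)-1-[3-methoxy-4-(methoxymethoxy)phenyl]pentan-3-one, via arene tricarbonylchromium complex 13 (not isolated)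
Conditions: 5 (1.5 equiv), THF (0.05 M), 50 °C, argon; then air, EtOAc, rt
Reagents that add atoms: none
Why: Proposed new method: thermal loss of one CO from 5 lets the terminal alkyne of 12 bind and insert into the Cr=C bond with its substituted carbon away from the carbene carbon (C5–C6), CO insertion then gives a chromium-bound dienylketene (C4a–C8a), and ring closure between the ketene carbon and the CH2 terminus of the enol ether (C8–C8a) followed by tautomerisation gives the phenol, which air frees from the Cr(CO)3 fragment. The closest known reaction type is the Dötz benzannulation of alkenyl(methoxy)carbene complexes of zerovalent chromium with terminal alkynes; the untested element is the 1-methoxy group on the alkenyl unit, which is cross-conjugated to the carbene carbon and should therefore leave the insertion sequence unchanged. Ring A is closed by a six-electron electrocyclisation of the metal-bound dienylketene. No stereocentre is formed, and the racemic silyloxy carbon is a spectator. The step needs the alkyne substituent to end next to the CO-derived C8a and needs phenol formation instead of cyclopentannulation or double alkyne insertion; the steric gap between H and the branched silyloxyalkyl group of a terminal alkyne should secure the first, and an alkenyl carbene in THF at low concentration with the carbene in excess should secure the second. The ketone, the silyl ether and the MOM ether should be inert under these neutral conditions.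

**Step 7**
Reactants: 14 racemic 5-[(tert-butyldimethylsilyl)oxy]-5-(2-hydroxy-4,5-dimethoxyphenyl)-1-[3-methoxy-4-(methoxymethoxy)phenyl]pentan-3-one
Product: 15 racemic 2-{1-[(tert-butyldimethylsilyl)oxy]-5-[3-methoxy-4-(methoxymethoxy)phenyl]-3-oxopentyl}-4,5-dimethoxyphenyl acetate
Conditions: Ac2O, pyridine, catalytic DMAP, CH2Cl2, 0 °C to rt
Reagents that add atoms: acetic anhydride, CC(=O)OC(C)=O
Why: Nucleophile-catalysed O-acylation of the phenol masks the oxidation-prone 4-methoxyphenol and removes the ortho-hydroxybenzyl arrangement before the benzylic oxygen is unmasked.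

**Step 8**
Reactants: 15 racemic 2-{1-[(tert-butyldimethylsilyl)oxy]-5-[3-methoxy-4-(methoxymethoxy)phenyl]-3-oxopentyl}-4,5-dimethoxyphenyl acetate
Product: 16 racemic 2-{1-hydroxy-5-[3-methoxy-4-(methoxymethoxy)phenyl]-3-oxopentyl}-4,5-dimethoxyphenyl acetate
Conditions: HF·pyridine, pyridine, THF, 0 °C to rt; used at once in step 9
Reagents that add atoms: none
Why: Fluoride-mediated cleavage of the Si–O bond under weakly acidic, pyridine-buffered conditions frees the alcohol without generating the alkoxide that would take the neighbouring acetyl group or trigger β-elimination.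

**Step 9**
Reactants: 16 racemic 2-{1-hydroxy-5-[3-methoxy-4-(methoxymethoxy)phenyl]-3-oxopentyl}-4,5-dimethoxyphenyl acetate
Product: 17 4,5-dimethoxy-2-{5-[3-methoxy-4-(methoxymethoxy)phenyl]-3-oxopentanoyl}phenyl acetate
Conditions: Dess–Martin periodinane (1.2 equiv), NaHCO3, CH2Cl2, 0 °C to rt
Reagents that add atoms: none
Why: Dess–Martin oxidation converts the secondary benzylic β-hydroxy ketone into the 1,3-diketone under neutral buffered conditions and removes the only stereocentre.

**Step 10**
Reactants: 17 4,5-dimethoxy-2-{5-[3-methoxy-4-(methoxymethoxy)phenyl]-3-oxopentanoyl}phenyl acetate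
Product: 19 2-[2-(4-hydroxy-3-methoxyphenyl)ethyl]-6,7-dimethoxy-4H-chromen-4-one, via free hydroxyaryl diketone 18 (not isolated)
Conditions: concentrated HCl, MeOH, 60 °C
Reagents that add atoms: none
Why: Acid methanolysis removes the aryl acetate and the MOM acetal, and the freed ring A phenol adds to the distal C2 carbonyl and loses water (classical acid cyclodehydration of a 1-(2-hydroxyaryl)-1,3-diketone to a chromone), forming O1–C2.

**Compound list**
1 | methyl vinyl ether | COC=C | starting material
2 | chromium hexacarbonyl Cr(CO)6 | O=C=[Cr](=C=O)(=C=O)(=C=O)(=C=O)=C=O | starting material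
3 | 1-methoxyvinyllithium | [Li]C(=C)OC | intermediate (not isolated)
4 | lithium pentacarbonyl(2-methoxyacryloyl)chromate (lithium acylchromate) | [Li+].[O-]C(=[Cr](=C=O)(=C=O)(=C=O)(=C=O)=C=O)C(=C)OC | intermediate (not isolated)
5 | pentacarbonyl[methoxy(1-methoxyethenyl)carbene]chromium | COC(=[Cr](=C=O)(=C=O)(=C=O)(=C=O)=C=O)C(=C)OC | intermediate
6 | 4-(4-hydroxy-3-methoxyphenyl)butan-2-one (zingerone) | COc1cc(CCC(C)=O)ccc1O | starting material
7 | 4-[3-methoxy-4-(methoxymethoxy)phenyl]butan-2-one | COCOc1ccc(CCC(C)=O)cc1OC | intermediate
8 | 3-(trimethylsilyl)prop-2-ynal | C[Si](C)(C)C#CC=O | starting material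
9 | lithium 4-[3-methoxy-4-(methoxymethoxy)phenyl]but-1-en-2-olate (lithium enolate of 7) | [Li+].[O-]C(=C)CCc1ccc(OCOC)c(OC)c1 | intermediate (not isolated)
10 | racemic 5-hydroxy-1-[3-methoxy-4-(methoxymethoxy)phenyl]-7-(trimethylsilyl)hept-6-yn-3-one | C[Si](C)(C)C#CC(O)CC(=O)CCc1ccc(OCOC)c(OC)c1 | intermediate
11 | racemic 5-[(tert-butyldimethylsilyl)oxy]-1-[3-methoxy-4-(methoxymethoxy)phenyl]-7-(trimethylsilyl)hept-6-yn-3-one | C[Si](C)(C)C#CC(O[Si](C)(C)C(C)(C)C)CC(=O)CCc1ccc(OCOC)c(OC)c1 | intermediate
12 | racemic 5-[(tert-butyldimethylsilyl)oxy]-1-[3-methoxy-4-(methoxymethoxy)phenyl]hept-6-yn-3-one | C#CC(O[Si](C)(C)C(C)(C)C)CC(=O)CCc1ccc(OCOC)c(OC)c1 | intermediate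
13 | racemic tricarbonylchromium complex of 14, Cr(CO)3 η6-bound to ring A | COc1cc(O)c(C(O[Si](C)(C)C(C)(C)C)CC(=O)CCc2ccc(OCOC)c(OC)c2)cc1OC.O=C=[Cr](=C=O)=C=O | intermediate (not isolated)
14 | racemic 5-[(tert-butyldimethylsilyl)oxy]-5-(2-hydroxy-4,5-dimethoxyphenyl)-1-[3-methoxy-4-(methoxymethoxy)phenyl]pentan-3-one | COc1cc(O)c(C(O[Si](C)(C)C(C)(C)C)CC(=O)CCc2ccc(OCOC)c(OC)c2)cc1OC | intermediate
15 | racemic 2-{1-[(tert-butyldimethylsilyl)oxy]-5-[3-methoxy-4-(methoxymethoxy)phenyl]-3-oxopentyl}-4,5-dimethoxyphenyl acetate | COc1cc(OC(C)=O)c(C(O[Si](C)(C)C(C)(C)C)CC(=O)CCc2ccc(OCOC)c(OC)c2)cc1OC | intermediate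
16 | racemic 2-{1-hydroxy-5-[3-methoxy-4-(methoxymethoxy)phenyl]-3-oxopentyl}-4,5-dimethoxyphenyl acetate | COc1cc(OC(C)=O)c(C(O)CC(=O)CCc2ccc(OCOC)c(OC)c2)cc1OC | intermediate
17 | 4,5-dimethoxy-2-{5-[3-methoxy-4-(methoxymethoxy)phenyl]-3-oxopentanoyl}phenyl acetate | COc1cc(OC(C)=O)c(C(=O)CC(=O)CCc2ccc(OCOC)c(OC)c2)cc1OC | intermediate
18 | 1-(2-hydroxy-4,5-dimethoxyphenyl)-5-(4-hydroxy-3-methoxyphenyl)pentane-1,3-dione | COc1cc(O)c(C(=O)CC(=O)CCc2ccc(O)c(OC)c2)cc1OC | intermediate (not isolated)
19 | 2-[2-(4-hydroxy-3-methoxyphenyl)ethyl]-6,7-dimethoxy-4H-chromen-4-one | COc1cc(CCc2cc(=O)c3cc(OC)c(OC)cc3o2)ccc1O | target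

**Total step count:** 10. **Longest linear sequence:** 9 steps (steps 2 to 10, from zingerone 6); step 1 is the side branch that supplies 5.

**Steps most likely to fail**

First, step 6, the labelled benzannulation. The enol ether carbene may decompose before the alkyne inserts, the dienylketene may be diverted to cyclopentannulation, or the free phenol may be lost through hemiketalisation with the chain ketone and ionisation at the benzylic silyloxy carbon. The fallback uses known chemistry and buys ring A. It sets out from ketone 7 and comes back at the target 19.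
- Purchased 2-hydroxy-4,5-dimethoxybenzoic acid is esterified (MeOH, H2SO4, reflux) to methyl 2-hydroxy-4,5-dimethoxybenzoate F1.
- F1 is protected (MOMCl, iPr2NEt, CH2Cl2) as methyl 4,5-dimethoxy-2-(methoxymethoxy)benzoate F2.
- Crossed Claisen condensation of 7 with F2 at the methyl group (NaH, THF, 65 °C) should give 1-[4,5-dimethoxy-2-(methoxymethoxy)phenyl]-5-[3-methoxy-4-(methoxymethoxy)phenyl]pentane-1,3-dione F3.
- The conditions of step 10 (HCl, MeOH, 60 °C) should strip both MOM groups and cyclodehydrate through 18 to 19.

Second, step 1. O-methylation of the acylate by the oxonium salt may be incomplete, or protonolysis may give the labile hydroxycarbene, and the crude lithium salt cannot be purified. The fallback sets out from the lithium acylate 4 and comes back at 5 by acylation and alcohol exchange instead of direct alkylation.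
- 4 is taken up in water and precipitated with Me4NBr as tetramethylammonium pentacarbonyl(2-methoxyacryloyl)chromate F4, a storable solid.
- F4 is acylated with acetyl bromide in CH2Cl2 at −40 °C to pentacarbonyl[acetoxy(1-methoxyethenyl)carbene]chromium F5.
- Methanol added to the same flask exchanges acetoxy for methoxy at the carbene carbon to give 5.

Third, step 8. The acetyl group may migrate from the phenol oxygen to the freed benzylic oxygen, or the β-hydroxy ketone may dehydrate to the styryl ketone, driven by conjugation with the electron-rich ring A. The fallback sets out from silyl ether 15 and comes back at diketone 17 without ever freeing the alcohol. DDQ in CH2Cl2 with pH 7 buffer at rt should abstract the benzylic hydride, which is activated by the para methoxy group at C7, and water then removes the silyl group from the resulting silyloxocarbenium ion to give the aryl ketone directly. This is the known oxidative desilylation of electron-rich benzylic silyl ethers, and it makes no compound outside the list.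

**Further compounds**
F1 | step 6 | methyl 2-hydroxy-4,5-dimethoxybenzoate | COC(=O)c1cc(OC)c(OC)cc1O
F2 | step 6 | methyl 4,5-dimethoxy-2-(methoxymethoxy)benzoate | COCOc1cc(OC)c(OC)cc1C(=O)OC
F3 | step 6 | 1-[4,5-dimethoxy-2-(methoxymethoxy)phenyl]-5-[3-methoxy-4-(methoxymethoxy)phenyl]pentane-1,3-dione | COCOc1cc(OC)c(OC)cc1C(=O)CC(=O)CCc1ccc(OCOC)c(OC)c1
F4 | step 1 | tetramethylammonium pentacarbonyl(2-methoxyacryloyl)chromate | C[N+](C)(C)C.[O-]C(=[Cr](=C=O)(=C=O)(=C=O)(=C=O)=C=O)C(=C)OC
F5 | step 1 | pentacarbonyl[acetoxy(1-methoxyethenyl)carbene]chromium | CC(=O)OC(=[Cr](=C=O)(=C=O)(=C=O)(=C=O)=C=O)C(=C)OC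
F0 | step 8 | none | none
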